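**Retrosynthetic overview**

- The C3 carbinol comes from a catalyst-controlled 1,2-reduction of an α'-bromo enone; the C4 bromide comes from α'-bromination of the spiro enone, with C4 set by equilibration.
- The spiro enone is cut by a Diels–Alder disconnection of ring B at the spiro carbon into 3,5,5-trimethyl-4-methylidenecyclohex-2-en-1-one (C10H14O, 150 g/mol) and 2-bromo-3-methylbuta-1,3-diene (C5H7Br, 147 g/mol); this late asymmetric cycloaddition sets the spiro stereocentre.
- The ring A dienone comes from mesityl oxide and methyl acetoacetate by Michael/aldol annulation; the ester carbon becomes the exocyclic methylene.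
- The bromodiene comes from 2-methylbut-3-yn-2-ol through 3-methylbuta-1,2-diene.
- Ring order: ring A first (step 1), ring B second (step 7).

Assumption: the sense of catalyst control in step 9 is assigned by model only, so the catalyst antipode that gives the drawn isomer is the one meant.

**Route**

Step 1
Reactants: 1 4-methylpent-3-en-2-one (mesityl oxide); 2 methyl 3-oxobutanoate (methyl acetoacetate)
Product: 4 methyl 2,6,6-trimethyl-4-oxocyclohex-2-ene-1-carboxylate (racemic), via Michael adduct 3 (not isolated)
Conditions: BF3·OEt2 (0.5 equiv), neat, 20 °C, 3 d; distillation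
Reagents that add atoms: none
Why: Lewis-acid promoted Michael addition of the acetoacetate enol to the enone gives 3, whose mesityl-derived methyl ketone then closes onto the acetoacetate ketone by intramolecular aldol condensation (Robinson-type annulation), placing the ester on the future spiro carbon; the single stereocentre is racemic and is erased in step 2.

Step 2
Reactants: 4 methyl 2,6,6-trimethyl-4-oxocyclohex-2-ene-1-carboxylate
Product: 5 methyl 4-methoxy-2,6,6-trimethylcyclohexa-1,3-diene-1-carboxylate
Conditions: HC(OMe)3 (3 equiv), MeOH, TsOH·H2O (2 mol %), 40 °C; Et3N quench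
Reagents that add atoms: trimethyl orthoformate, COC(OC)OC
Why: Acid-catalysed enol ether formation under thermodynamic control removes the proton that is γ to the ketone and α to the ester, giving the through-conjugated push–pull dienol ether, which masks the ketone against hydride and flattens the former stereocentre.

Step 3
Reactants: 5 methyl 4-methoxy-2,6,6-trimethylcyclohexa-1,3-diene-1-carboxylate
Product: 7 3,5,5-trimethyl-4-methylidenecyclohex-2-en-1-one, via dienyl alcohol 6 (not isolated)
Conditions: LiAlH4 (1.0 equiv), Et2O, −20 to 0 °C; then 2 M HCl, THF, 20 to 45 °C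
Reagents that add atoms: water, O
Why: Hydride reduction of the ester gives allylic alcohol 6, and on acid treatment the enol ether expels the protonated hydroxyl and is hydrolysed (a vinylogous Stork–Danheiser-type hydrolysis–elimination), so the former ester carbon becomes the exocyclic methylene of the linearly conjugated dienone; no stereocentre is involved.

Step 4
Reactants: 8 2-methylbut-3-yn-2-ol
Product: 9 3-chloro-3-methylbut-1-yne
Conditions: conc. HCl, CaCl2, CuCl (cat.), copper powder, 0 to 20 °C
Reagents that add atoms: hydrogen chloride, Cl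
Why: SN1-type substitution of the tertiary propargylic alcohol by chloride, assisted by CuCl, is the classical preparation of tertiary propargylic chlorides; no stereocentre.

Step 5
Reactants: 9 3-chloro-3-methylbut-1-yne
Product: 10 3-methylbuta-1,2-diene
Conditions: Zn/Cu couple, EtOH, 60 °C, product distilled out as formed
Reagents that add atoms: none
Why: Reductive SN2' dehalogenation (propargyl-to-allene transposition through a propargyl/allenyl zinc species protonated by ethanol) gives the terminal allene, which leaves the mixture by distillation; no stereocentre.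

Step 6
Reactants: 10 3-methylbuta-1,2-diene
Product: 12 2-bromo-3-methylbuta-1,3-diene, via allylic dibromide 11 (not isolated)
Conditions: Br2 (1.0 equiv), Et2O, −78 °C; then KOC(CH3)3 (1.1 equiv), THF, −78 to 0 °C; distil, store cold over BHT
Reagents that add atoms: bromine, BrBr
Why: Electrophilic addition of bromine to the more electron-rich trisubstituted π-bond of the allene puts bromine on the central carbon and bromide on the tertiary allylic carbon to give 11, and E2 dehydrobromination toward a methyl group then gives the 2-bromodiene (any allylic isomer of 11 converges by 1,4-elimination); no stereocentre.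

Step 7
Reactants: 7 3,5,5-trimethyl-4-methylidenecyclohex-2-en-1-one; 12 2-bromo-3-methylbuta-1,3-diene
Product: 13 (6R)-8-bromo-1,5,5,9-tetramethylspiro[5.5]undeca-1,8-dien-3-one
Conditions: 12 (3 equiv), imidodiphosphorimidate Brønsted acid HN[P(=NSO2CF3)(O2Ar*)]2 (5 mol %, using the enantiomer that gives (6R)-13; O2Ar* = 3,3'-bis[3,5-bis(trifluoromethyl)phenyl]-1,1'-binaphthalene-2,2'-diolate), CH2Cl2, −40 to −20 °C
Reagents that add atoms: none
Why: Brønsted-acid catalysed, strongly asynchronous Diels–Alder cycloaddition in which the O-protonated dienone reacts at its exocyclic methylene, the diene terminus next to the methyl-bearing carbon bonds first so that methyl (not bromine) sits on the developing cationic carbon and ends para to the spiro atom, and the confined chiral counter-anion shields one face of the flat dienophile so that the only new stereocentre (C6, R) is set under catalyst control.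

Step 8
Reactants: 13 (6R)-8-bromo-1,5,5,9-tetramethylspiro[5.5]undeca-1,8-dien-3-one
Product: 16 (4S,6S)-4,8-dibromo-1,5,5,9-tetramethylspiro[5.5]undeca-1,8-dien-3-one, via trimethylsilyl dienol ether 14 (not isolated), via C4-epimeric bromo ketone 15 (not isolated)
Conditions: LiN(iPr)2 (1.1 equiv), Me3SiCl (1.3 equiv), THF, −78 °C; NBS (1.05 equiv), THF, −78 to 0 °C; then LiBr (1 equiv), Et3N (0.3 equiv), THF, 20 °C; chromatography
Reagents that add atoms: N-bromosuccinimide, O=C1CCC(=O)N1Br
Why: Kinetic α'-deprotonation of the enone with internal silyl trapping gives 14, and electrophilic α-bromination of this silyl enol ether occurs at C4; the doubly activated C4–H then lets kinetic epimer 15 equilibrate by soft enolisation to the expected more stable (4S) isomer, in which bromine is equatorial and cis to the flat C7–C8 arm that prefers the in-plane site beside the C1 methyl group.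

Step 9
Reactants: 16 (4S,6S)-4,8-dibromo-1,5,5,9-tetramethylspiro[5.5]undeca-1,8-dien-3-one
Product: 17 (3S,4S,6S)-4,8-dibromo-1,5,5,9-tetramethylspiro[5.5]undeca-1,8-dien-3-ol
Conditions: (R)-2-methyl-CBS-oxazaborolidine [(R)-1-methyl-3,3-diphenyltetrahydro-1H,3H-pyrrolo[1,2-c][1,3,2]oxazaborole] (0.2 equiv), catecholborane (1.8 equiv), toluene, −78 °C; MeOH quench, pH 7 work-up
Reagents that add atoms: none
Why: Corey–Bakshi–Shibata 1,2-reduction in which the catalyst boron binds the carbonyl lone pair on the side of the flat vinylic C2–H (the equatorial C4 bromine blocks the other), so the brominated flank acts as the large group and the (R)-catalyst delivers hydride to the face cis to the C4 bromine, setting C3 as S with the hydroxyl trans to bromine and leaving both C–Br bonds and the alkenes untouched.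

**Compound list**

1 | 4-methylpent-3-en-2-one (mesityl oxide) | CC(=O)C=C(C)C | starting material
2 | methyl 3-oxobutanoate (methyl acetoacetate) | COC(=O)CC(C)=O | starting material
3 | methyl 2-acetyl-3,3-dimethyl-5-oxohexanoate (racemic Michael adduct) | COC(=O)C(C(C)=O)C(C)(C)CC(C)=O | intermediate
4 | methyl 2,6,6-trimethyl-4-oxocyclohex-2-ene-1-carboxylate (racemic) | COC(=O)C1C(C)=CC(=O)CC1(C)C | intermediate
5 | methyl 4-methoxy-2,6,6-trimethylcyclohexa-1,3-diene-1-carboxylate | COC(=O)C1=C(C)C=C(OC)CC1(C)C | intermediate
6 | (4-methoxy-2,6,6-trimethylcyclohexa-1,3-dien-1-yl)methanol | OCC1=C(C)C=C(OC)CC1(C)C | intermediate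
7 | 3,5,5-trimethyl-4-methylidenecyclohex-2-en-1-one | CC1=CC(=O)CC(C)(C)C1=C | intermediate
8 | 2-methylbut-3-yn-2-ol | CC(C)(O)C#C | starting material
9 | 3-chloro-3-methylbut-1-yne | CC(C)(Cl)C#C | intermediate
10 | 3-methylbuta-1,2-diene | CC(C)=C=C | intermediate
11 | 2,3-dibromo-3-methylbut-1-ene | C=C(Br)C(C)(C)Br | intermediate
12 | 2-bromo-3-methylbuta-1,3-diene | C=C(C)C(Br)=C | intermediate
13 | (6R)-8-bromo-1,5,5,9-tetramethylspiro[5.5]undeca-1,8-dien-3-one | CC1=CC(=O)CC(C)(C)[C@]12CCC(C)=C(Br)C2 | intermediate
14 | [(6S)-8-bromo-1,5,5,9-tetramethylspiro[5.5]undeca-1,3,8-trien-3-yl]oxy(trimethyl)silane | CC1=CC(O[Si](C)(C)C)=CC(C)(C)[C@]12CCC(C)=C(Br)C2 | intermediate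
15 | (4R,6S)-4,8-dibromo-1,5,5,9-tetramethylspiro[5.5]undeca-1,8-dien-3-one | CC1=CC(=O)[C@H](Br)C(C)(C)[C@]12CCC(C)=C(Br)C2 | intermediate
16 | (4S,6S)-4,8-dibromo-1,5,5,9-tetramethylspiro[5.5]undeca-1,8-dien-3-one | CC1=CC(=O)[C@@H](Br)C(C)(C)[C@]12CCC(C)=C(Br)C2 | intermediate
17 | (3S,4S,6S)-4,8-dibromo-1,5,5,9-tetramethylspiro[5.5]undeca-1,8-dien-3-ol | CC1=C[C@H](O)[C@@H](Br)C(C)(C)[C@]12CCC(C)=C(Br)C2 | target

**Step count**

Total step count: 9. Longest linear sequence: 6 steps (steps 1–3 then 7–9; the diene branch, steps 4–6 then 7–9, is equally long).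

**Steps most likely to fail**

Step 7. Enantiofacial control at the remote exocyclic carbon of a dienone, with an electron-poor bromodiene and methyl-versus-bromine regiocontrol, has no exact precedent. The fallback sets out from 7 and 12. The cycloaddition is run with the achiral Lewis acid Me2AlCl (1.1 equiv, CH2Cl2, −78 to −20 °C), which gives 13 together with its mirror image (6S)-8-bromo-1,5,5,9-tetramethylspiro[5.5]undeca-1,8-dien-3-one F1. Preparative supercritical-fluid chromatography on a chiral stationary phase removes F1, and the route is rejoined at 13.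

Step 8. Bromination at C4 rather than at the γ-methyl, and the C4 configuration relative to the spiro centre, rest on small conformational energy differences. The fallback sets out from 13. Condensation with 4-methylbenzenesulfonohydrazide in MeOH gives N'-[(6R)-8-bromo-1,5,5,9-tetramethylspiro[5.5]undeca-1,8-dien-3-ylidene]-4-methylbenzenesulfonohydrazide F2. A Shapiro reaction with LiN(iPr)2 (3 equiv, THF, −78 to 20 °C) gives the ring A diene (6S)-8-bromo-1,5,5,9-tetramethylspiro[5.5]undeca-1,3,8-triene F3. NBS in aqueous 1,2-dimethoxyethane at 0 °C then adds bromine at C4 and water anti at the allylic C3 position, which makes the trans-bromohydrin in one operation. This replaces steps 8 and 9 and comes back to the route at 17.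

Step 9. The oxazaborolidine has to override whatever facial bias the hindered bromo ketone has, and hydride delivery cis to the bromine is also the face flanked by the axial C5 methyl group. The fallback sets out from 16. Reduction with iBu2AlH (toluene, −78 °C) from the opposite face gives the cis-bromohydrin (3R,4S,6S)-4,8-dibromo-1,5,5,9-tetramethylspiro[5.5]undeca-1,8-dien-3-ol F4. Mitsunobu inversion (4-nitrobenzoic acid, PPh3, diisopropyl azodicarboxylate, THF, 0 °C) gives (3S,4S,6S)-4,8-dibromo-1,5,5,9-tetramethylspiro[5.5]undeca-1,8-dien-3-yl 4-nitrobenzoate F5. Methanolysis with K2CO3 in MeOH at 0 °C removes the ester and comes back to the route at 17.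

Further compounds
F1 | step 7 | (6S)-8-bromo-1,5,5,9-tetramethylspiro[5.5]undeca-1,8-dien-3-one | CC1=CC(=O)CC(C)(C)[C@@]12CCC(C)=C(Br)C2
F2 | step 8 | N'-[(6R)-8-bromo-1,5,5,9-tetramethylspiro[5.5]undeca-1,8-dien-3-ylidene]-4-methylbenzenesulfonohydrazide | CC1=CC(=NNS(=O)(=O)c3ccc(C)cc3)CC(C)(C)[C@]12CCC(C)=C(Br)C2
F3 | step 8 | (6S)-8-bromo-1,5,5,9-tetramethylspiro[5.5]undeca-1,3,8-triene | CC1=CC=CC(C)(C)[C@]12CCC(C)=C(Br)C2
F4 | step 9 | (3R,4S,6S)-4,8-dibromo-1,5,5,9-tetramethylspiro[5.5]undeca-1,8-dien-3-ol | CC1=C[C@@H](O)[C@@H](Br)C(C)(C)[C@]12CCC(C)=C(Br)C2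
F5 | step 9 | (3S,4S,6S)-4,8-dibromo-1,5,5,9-tetramethylspiro[5.5]undeca-1,8-dien-3-yl 4-nitrobenzoate | CC1=C[C@H](OC(=O)c3ccc(cc3)[N+](=O)[O-])[C@@H](Br)C(C)(C)[C@]12CCC(C)=C(Br)C2
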